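(The numbers in the tables come from a simulation for substances that don't exist.)

The partner is counted first. Taken as one partner per target and two per over-reaction product, Tuesday's last readings sum to 104% of the substrate charge and Friday's reading at 1.00 h to 105%, against 105% charged. The plateaus therefore read as the partner, the limiting reagent, used up.

all flasks: partner 1.05 equiv

| charge | substrate | remark | time |
|---|---|---|---|
| Tuesday's | 0.25 M | run made earlier |  |
| Friday's | 0.40 M | run made earlier |  |
| flask | 0.18 M |  | 4.0 h |

| run | time / h | target / % | over-reaction product / % | substrate / % |
|---|---|---|---|---|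
| Tuesday's | 0.200 | 1 | 0 | 103 |
| Tuesday's | 0.333 | 1 | 3 | 98 |
| Tuesday's | 0.417 | 4 | 1 | 98 |
| Tuesday's | 0.667 | 35 | 6 | 58 |
| Tuesday's | 1.00 | 59 | 13 | 28 |
| Tuesday's | 1.50 | 65 | 18 | 18 |
| Tuesday's | 2.50 | 64 | 20 | 18 |
| Friday's | 0.133 | 0 | 1 | 102 |
| Friday's | 0.333 | 57 | 8 | 37 |
| Friday's | 0.667 | 71 | 14 | 11 |
| Friday's | 1.00 | 73 | 16 | 10 |
| Friday's | 1.33 | 73 | 16 | 10 |
| Friday's | 2.00 | 74 | 17 | 12 |
| Friday's | 2.50 | 73 | 14 | 9 |

(each reading ± 1.5 percentage points)

- how much target the flask holds at 4.0 h, in percent of the substrate charged
- how much over-reaction product the flask holds at 4.0 h, in percent of the substrate charged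
- how much substrate the flask holds at 4.0 h, in percent of the substrate charged

What remains to be found is how the partner divides between the two products. Dividing over-reaction product by target on the plateau drops time out and leaves an end-point ratio, which belongs to the finished run and not to a moment inside it. It reads 0.312 on Tuesday's run and 0.219 on Friday's, which is a power 0.755 of dilution. Carried to this flask, my reckoning gives 0.400, the over-reaction ratio. Each target then costs 1.80 partners, counting its share of over-reaction, so the charge yields target 58.3%, over-reaction product 23.3% and substrate 18.3%.

A second way scales the substrate readings directly, with power 1.25, and gives 27.1%. The two ways part, and the second is the unsound one: it ignores the partner charge and takes a small reading to a steeper power. Tuesday's three readings also sum to 102%.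

The forecast gives target 59.5%, over-reaction product 23% and substrate 18%, and expects that “the reaction should still finish by about 2.5 h, before 4 h”. Its target stands above my 58.3%.

The flask gives target 58.2%, over-reaction product 23.2% and substrate 18.5%.

    substrate + partner + released group → target + 2 released group (k = 0.0592 M⁻² s⁻¹)
    substrate + partner → target + released group (k = 1.74 × 10⁻⁶ M⁻¹ s⁻¹)
    partner + target → over-reaction product (k = 0.00187 M⁻¹ s⁻¹)

The flask's ratio is 0.399, against 0.400 reckoned, with 0.30% of its partner left. The neighbouring flask, the same charge read at 1.5 h, has 31.9% of its partner left. Its spent partner, 71.5% of the substrate charged, divided by 1.80, gives target 39.7% and over-reaction product 15.9%. That neighbour holds target 46.1% and over-reaction product 12.7%, a ratio of 0.275.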